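The constants come from no measurement; the rest is arithmetic.

Reagent in the second phase takes 18.6 s to cross, the chair opened, while reagent in the reaction phase lasts 3.45 s against starting material as charged, so the crossing is far slower than the use and, at the start, is the rate-limiting step. The meeting took this flask as its single item:

starting material 0.50 mM; reagent in the second phase 1.00 equiv; protic impurity 0.100 mM; time 40 s; volume of the second phase over the first 1.0

* how much target and product in the second phase together there is at 40 s, in percent of the starting material charged
* the change that raises the amount of target and product in the second phase together at 40 s, in percent of the starting material charged most ("none" if none brings more than 2 percentage points) (alder / elm / oak / none)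
* amount of target and product in the second phase together at 40 s, in percent of the starting material charged, after alder

- what is said of target includes product in the second phase
- in the second phase: reagent in the second phase, product in the second phase; everything else is in the first
- charges count per volume of the first phase; a concentration in a rate is the amount of a species over the volume of its own phase; every rate counts per litre of the first phase
- run time (flask): 40 s

The chair defined that first figure as the release time: partition ratio times volume ratio over transfer coefficient, the time in which the second-phase reagent falls by a factor of e if nothing flows back.

I then put the balance of the reagent on the table. Each unit charged stands in the second phase, stands in the reaction phase, or has reacted. With no return flow, the share that has crossed by 40 s is one minus the exponential of minus time over release time, 88.3%. With 1.00 equiv charged, I argued, that share of the starting material is the ceiling on target made by 40 s, and my reckoning stopped there.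

On the changes, I said alder lifts the crossed share to 98.6%, while elm brings across reagent equal to 177% of the starting material charged, more reagent than alder brings, so I chose elm. Oak acts on a crossing of 0.217 s, much shorter than the release time, so I expected nothing from it.

The forecast's author reported 58%, elm as the best change, and 59% after alder, on the ground that “Reagent feed from the second phase limits the rate”.

The equations were then opened:

    reagent in the reaction phase ⇌ reagent in the second phase, rate k1*([reagent in the reaction phase] - [reagent in the second phase]/K1) per volume of the first phase (K1 = 0.41, k1 = 0.022 s⁻¹)
    starting material + reagent in the reaction phase → target (k2 = 580 M⁻¹ s⁻¹)
    target ⇌ product in the second phase, rate k3*([target] - [product in the second phase]/K3) per volume of the first phase (K3 = 0.39, k3 = 1.8 s⁻¹)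
    target → decomposed product (k4 = 0.0096 s⁻¹)
    starting material + protic impurity → quenched substrate (k5 = 130 M⁻¹ s⁻¹)
    reagent in the reaction phase + target → over-reaction product (k6 = 27 M⁻¹ s⁻¹)

The flask gives 56.4%, close to the forecast, with elm best at 7.9 percentage points over alder's 4.8 points and 61.2% after alder. At 40.0 s the second phase of this flask still held 16.5% of its charge, so 83.5% had left it, a little less than the ceiling of 88.3%.

Read at 15 s, the same flask has a release-time ceiling of 55.4%. The computed neighbour had lost 52.4% of its second-phase reagent and held 35.4% of target and product in the second phase together.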